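**Retrosynthetic overview**
- Rings A and B are never built. Both arrive as the intact arene of 2,3-dibromobenzoic acid with Br already on C2 and C3, so no ring is formed and no bromination has to be directed.
- Feature used: in each 2,3-dibromo-5-oxygenated ring, C4–H lies between C3–Br and the C5–O substituent. It is the most acidic ring hydrogen, and C4 is the carbon that still lacks its oxygen.
- Last bonds made: C4–O in ring A and C4–O in ring B, formed together by twofold magnesiation, borylation and oxidation of the bis(methoxymethyl)-protected dibenzyl ether. Acetal removal then ends the route.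
- Before that: the central CH2–O–CH2 link, by Williamson coupling of one benzylic alcohol with the bromide made from it.
- First: C5–O, by sterically governed C–H borylation and oxidation of methyl 2,3-dibromobenzoate.

Key step: step 7

Remark: all locants follow the benzyl numbering of the target (C1 carries the CH2O arm, C2 and C3 the bromines, C4 and C5 the oxygens, C6 the hydrogen), and the target has no stereocentre, so no SMILES carries a stereo descriptor.

Step 1
Reactants: 1 2,3-dibromobenzoic acid
Product: 2 methyl 2,3-dibromobenzoate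
Conditions: MeOH, H2SO4 (cat.), reflux
Reagents that add atoms: methanol, CO
Why: Fischer esterification, which a single ortho bromine does not seriously hinder, masks the acidic proton that would otherwise consume the boron reagent and the catalyst of step 2.

Step 2
Reactants: 2 methyl 2,3-dibromobenzoate; 3 bis(pinacolato)diboron
Product: 5 methyl 2,3-dibromo-5-hydroxybenzoate, via C5 pinacol boronate 4 (not isolated)
Conditions: [Ir(OMe)(cod)]2 (1.5 mol %), dtbpy (3 mol %), 3 (0.6 equiv), THF, 65 °C; evaporate; KHSO5 (as 2KHSO5·KHSO4·K2SO4), acetone/H2O, rt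
Reagents that add atoms: KHSO5 (potassium peroxymonosulfate), [K+].[O-]S(=O)(=O)OO
Why: Iridium-catalysed, sterically governed aromatic C–H borylation should pick C5–H, the only ring hydrogen of 2 without an ortho substituent (C4–H adjoins Br, C6–H adjoins CO2Me), without touching the C–Br bonds, and the one-pot peroxymonosulfate oxidation moves the aryl group from boron to oxygen at the same carbon.

Step 3
Reactants: 5 methyl 2,3-dibromo-5-hydroxybenzoate; 6 chloromethyl methyl ether
Product: 7 methyl 2,3-dibromo-5-(methoxymethoxy)benzoate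
Conditions: 6, i-Pr2NEt, CH2Cl2, 0 °C → rt
Reagents that add atoms: chloromethyl methyl ether (6), COCCl
Why: O-alkylation of the acidic phenol by the highly electrophilic alpha-chloro ether installs an acetal that survives hydride, base and organomagnesium chemistry and later anchors the amide base next to C4.

Step 4
Reactants: 7 methyl 2,3-dibromo-5-(methoxymethoxy)benzoate
Product: 8 [2,3-dibromo-5-(methoxymethoxy)phenyl]methanol
Conditions: i-Bu2AlH (2.5 equiv), CH2Cl2, −78 → 0 °C; aq. KNaC4H4O6
Reagents that add atoms: none
Why: Ester-to-alcohol reduction by i-Bu2AlH, a hydride that at low temperature touches neither the aryl bromides nor the acetal.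

Step 5
Reactants: 8 [2,3-dibromo-5-(methoxymethoxy)phenyl]methanol (one half of the batch)
Product: 9 2,3-dibromo-5-(methoxymethoxy)benzyl bromide
Conditions: CBr4, PPh3, CH2Cl2, 0 °C
Reagents that add atoms: carbon tetrabromide, BrC(Br)(Br)Br
Why: Appel reaction, an SN2 bromination of the primary benzylic alcohol under essentially neutral conditions, so that the acid-labile acetal is not exposed to HBr as it would be with PBr3.

Step 6
Reactants: 8 [2,3-dibromo-5-(methoxymethoxy)phenyl]methanol (other half of the batch); 9 2,3-dibromo-5-(methoxymethoxy)benzyl bromide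
Product: 11 bis[2,3-dibromo-5-(methoxymethoxy)benzyl] ether, via sodium alkoxide 10 (not isolated)
Conditions: NaH, THF, 0 °C; then 9, Bu4NI (cat.), 0 °C → rt
Reagents that add atoms: none
Why: Williamson ether synthesis, in which the primary alkoxide 10 displaces bromide from the primary benzylic bromide 9 by SN2 with iodide catalysis, the aryl bromides and acetals being inert to NaH.

Step 7
Reactants: 11 bis[2,3-dibromo-5-(methoxymethoxy)benzyl] ether; 12 trimethyl borate
Product: 15 bis[2,3-dibromo-4-hydroxy-5-(methoxymethoxy)benzyl] ether, via bis(arylmagnesium chloride) 13 (not isolated), via bis(trimethoxyborate) 14 (not isolated)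
Conditions: TMPMgCl·LiCl (TMP = 2,2,6,6-tetramethylpiperidin-1-yl, 3 equiv), THF, −40 → −10 °C; 12 (6 equiv), −40 → 0 °C; aq. NaOH, 30% H2O2, 0 °C; 1 M HCl to pH 6
Reagents that add atoms: hydrogen peroxide, OO
Why: Directed ortho-magnesiation followed by borate formation and peroxide oxidation is a sequence known for bromoarenes that carry an acetal-protected phenol: TMPMgCl·LiCl binds to the OCH2OCH3 oxygens at C5 and takes the neighbouring C4 proton in ring A and in ring B, a proton made acidic by the ortho C3–Br and the meta C2–Br. The selectivity needed is C4 over C6 in both rings, and the substrate secures it because C6–H shares the acetal neighbour but has no adjacent halogen and sits next to the CH2O arm, so acidity and coordination together point to C4. The largely covalent C–Mg bonds of 13 should hold at or below −10 °C, so neither loss of MgBrCl to an aryne nor bromine migration is expected, and an amide base can neither exchange bromine for magnesium nor, at this basicity, deprotonate the benzylic CH2 groups toward a Wittig rearrangement. B(OMe)3 turns each C–Mg bond into the borate of 14, hydroperoxide adds to boron, and the aryl group shifts from boron to oxygen at the same carbon, which makes both C4–O bonds in one flask. No ring is closed and no stereocentre is created.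

Step 8
Reactants: 15 bis[2,3-dibromo-4-hydroxy-5-(methoxymethoxy)benzyl] ether
Product: 17 bis(2,3-dibromo-4,5-dihydroxybenzyl) ether, via bis(trimethylsilyl ether) 16 (not isolated)
Conditions: Me3SiBr (5 equiv), 4 Å MS, CH2Cl2, −40 → −10 °C; cold aq. Na2HPO4/NaH2PO4 (pH 7)
Reagents that add atoms: none
Why: Silyl-halide cleavage of an aryl acetal, in which Me3SiBr silylates the aryl oxygen of the acetal and bromide removes the CH2OCH3 carbon to leave silyl ether 16, which the buffer hydrolyses, while the central ether, less reactive toward silicon than an acetal and attached to rings deactivated by two bromines, should persist at low temperature in a medium free of alcohols that could exchange a para-hydroxybenzylic ether.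

**Compound list**
1 | 2,3-dibromobenzoic acid | OC(=O)c1cccc(Br)c1Br | starting material
2 | methyl 2,3-dibromobenzoate | COC(=O)c1cccc(Br)c1Br | intermediate
3 | bis(pinacolato)diboron | CC1(C)OB(OC1(C)C)B1OC(C)(C)C(C)(C)O1 | starting material
4 | methyl 2,3-dibromo-5-(4,4,5,5-tetramethyl-1,3,2-dioxaborolan-2-yl)benzoate | COC(=O)c1cc(cc(Br)c1Br)B1OC(C)(C)C(C)(C)O1 | intermediate
5 | methyl 2,3-dibromo-5-hydroxybenzoate | COC(=O)c1cc(O)cc(Br)c1Br | intermediate
6 | chloromethyl methyl ether | COCCl | starting material
7 | methyl 2,3-dibromo-5-(methoxymethoxy)benzoate | COC(=O)c1cc(OCOC)cc(Br)c1Br | intermediate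
8 | [2,3-dibromo-5-(methoxymethoxy)phenyl]methanol | COCOc1cc(CO)c(Br)c(Br)c1 | intermediate
9 | 2,3-dibromo-5-(methoxymethoxy)benzyl bromide | COCOc1cc(CBr)c(Br)c(Br)c1 | intermediate
10 | sodium [2,3-dibromo-5-(methoxymethoxy)phenyl]methanolate | [Na+].[O-]Cc1cc(OCOC)cc(Br)c1Br | intermediate
11 | bis[2,3-dibromo-5-(methoxymethoxy)benzyl] ether | COCOc1cc(COCc2cc(OCOC)cc(Br)c2Br)c(Br)c(Br)c1 | intermediate
12 | trimethyl borate | COB(OC)OC | starting material
13 | bis[2,3-dibromo-4-(chloromagnesio)-5-(methoxymethoxy)benzyl] ether | COCOc1cc(COCc2cc(OCOC)c([Mg]Cl)c(Br)c2Br)c(Br)c(Br)c1[Mg]Cl | intermediate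
14 | bis[2,3-dibromo-5-(methoxymethoxy)-4-(trimethoxyboranuidyl)benzyl] ether, bis(chloromagnesium) salt | COCOc1cc(COCc2cc(OCOC)c([B-](OC)(OC)OC)c(Br)c2Br)c(Br)c(Br)c1[B-](OC)(OC)OC.[Mg+]Cl.[Mg+]Cl | intermediate
15 | bis[2,3-dibromo-4-hydroxy-5-(methoxymethoxy)benzyl] ether | COCOc1cc(COCc2cc(OCOC)c(O)c(Br)c2Br)c(Br)c(Br)c1O | intermediate
16 | bis[2,3-dibromo-4-hydroxy-5-(trimethylsilyloxy)benzyl] ether | C[Si](C)(C)Oc1cc(COCc2cc(O[Si](C)(C)C)c(O)c(Br)c2Br)c(Br)c(Br)c1O | intermediate
17 | bis(2,3-dibromo-4,5-dihydroxybenzyl) ether | Oc1cc(COCc2cc(O)c(O)c(Br)c2Br)c(Br)c(Br)c1O | target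

**Total step count:** 8
**Longest linear sequence:** 8 (1 → 2 → 5 → 7 → 8 → 9 → 11 → 15 → 17)

**Steps most likely to fail**

**Step 7.**
- What may go wrong: the C3 bromine is pressed toward C4–H by the C2 bromine and may slow proton removal. Then only one ring may be metalated, deprotonation at C6 may compete, or the warming needed for conversion may start loss of MgBrCl toward an aryne.
- Fallback (sets out from 8, comes back at 17): the oxygenation leaves the two-directional setting and is done on one ring before the ether is built.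
- Alcohol 8 is silylated (i-Pr3SiCl, imidazole, DMF) to the benzylic triisopropylsilyl ether F1, whose bulky silyl group screens C6.
- TMPMgCl·LiCl gives the C4 arylmagnesium chloride F2, B(OMe)3 gives the trimethoxyborate F3, and NaOH/H2O2 gives the C4 phenol F4. F4 can be freed from any positional isomer and from recovered F1 by chromatography.
- MOMCl/i-Pr2NEt caps the new phenol to give the 4,5-bis(methoxymethyl) ether F5, and Bu4NF releases the benzylic alcohol F6.
- CBr4/PPh3 turns half of F6 into the benzylic bromide F7, and NaH converts the other half into the sodium alkoxide F8. F8 couples with F7 to the tetrakis(methoxymethyl) dibenzyl ether F9.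
- Me3SiBr under the conditions of step 8 passes through the tetrakis(trimethylsilyl) ether F10 and gives 17 on buffered work-up.

**Step 8.**
- What may go wrong: the free para C4–OH may assist ionisation of the benzylic C–O bond under the silyl bromide or under adventitious HBr. That would cut the central ether and lead to oligomerisation.
- Fallback (sets out from 15, comes back at 17): the para oxygen is switched off electronically before the acidic step and is unveiled last under non-acidic conditions.
- Ac2O, pyridine and DMAP (cat.) give the bis(C4 acetate) F11.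
- Me3SiBr then cleaves the acetals through the bis(C5 trimethylsilyl ether) F12 to the bis(4-acetoxy-5-hydroxybenzyl) ether F13. The acetoxy group is too poor a donor to support a benzylic cation.
- N2H4·H2O in THF at 0 °C removes the aryl acetates by aminolysis in a reducing medium that also protects the catechols, giving 17.

**Step 2.**
- What may go wrong: the iridium catalyst may stall on the dihalogenated arene, borylation may leak to C4, or the peroxymonosulfate may over-oxidise the freshly formed phenol.
- Fallback (sets out from 2, comes back at 5): the C5 oxygen is brought in by electronically controlled aromatic substitution instead of C–H borylation.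
- HNO3/H2SO4 at 0 °C should nitrate C5, the position meta to the ester and para to C2–Br, to give methyl 2,3-dibromo-5-nitrobenzoate F14.
- Fe/NH4Cl in EtOH/H2O reduces it, without hydrogenolysis of C–Br, to methyl 5-amino-2,3-dibromobenzoate F15.
- NaNO2 in aq. H2SO4 at 0 °C gives the arenediazonium hydrogen sulfate F16.
- Cu2O/Cu(NO3)2 in water at rt (Sandmeyer-type hydroxydediazoniation) delivers 5 without the hot acid that would hydrolyse the ester.

**Further compounds**
F1 | step 7 | {[2,3-dibromo-5-(methoxymethoxy)benzyl]oxy}triisopropylsilane | COCOc1cc(CO[Si](C(C)C)(C(C)C)C(C)C)c(Br)c(Br)c1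
F2 | step 7 | {[2,3-dibromo-4-(chloromagnesio)-5-(methoxymethoxy)benzyl]oxy}triisopropylsilane | COCOc1cc(CO[Si](C(C)C)(C(C)C)C(C)C)c(Br)c(Br)c1[Mg]Cl
F3 | step 7 | chloromagnesium trimethoxyborate at C4 of F1 | COCOc1cc(CO[Si](C(C)C)(C(C)C)C(C)C)c(Br)c(Br)c1[B-](OC)(OC)OC.[Mg+]Cl
F4 | step 7 | 2,3-dibromo-6-(methoxymethoxy)-4-{[(triisopropylsilyl)oxy]methyl}phenol | COCOc1cc(CO[Si](C(C)C)(C(C)C)C(C)C)c(Br)c(Br)c1O
F5 | step 7 | {[2,3-dibromo-4,5-bis(methoxymethoxy)benzyl]oxy}triisopropylsilane | COCOc1cc(CO[Si](C(C)C)(C(C)C)C(C)C)c(Br)c(Br)c1OCOC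
F6 | step 7 | [2,3-dibromo-4,5-bis(methoxymethoxy)phenyl]methanol | COCOc1cc(CO)c(Br)c(Br)c1OCOC
F7 | step 7 | 2,3-dibromo-4,5-bis(methoxymethoxy)benzyl bromide | COCOc1cc(CBr)c(Br)c(Br)c1OCOC
F8 | step 7 | sodium [2,3-dibromo-4,5-bis(methoxymethoxy)phenyl]methanolate | [Na+].[O-]Cc1cc(OCOC)c(OCOC)c(Br)c1Br
F9 | step 7 | bis[2,3-dibromo-4,5-bis(methoxymethoxy)benzyl] ether | COCOc1cc(COCc2cc(OCOC)c(OCOC)c(Br)c2Br)c(Br)c(Br)c1OCOC
F10 | step 7 | bis[2,3-dibromo-4,5-bis(trimethylsilyloxy)benzyl] ether | C[Si](C)(C)Oc1cc(COCc2cc(O[Si](C)(C)C)c(O[Si](C)(C)C)c(Br)c2Br)c(Br)c(Br)c1O[Si](C)(C)C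
F11 | step 8 | bis[4-acetoxy-2,3-dibromo-5-(methoxymethoxy)benzyl] ether | COCOc1cc(COCc2cc(OCOC)c(OC(C)=O)c(Br)c2Br)c(Br)c(Br)c1OC(C)=O
F12 | step 8 | bis[4-acetoxy-2,3-dibromo-5-(trimethylsilyloxy)benzyl] ether | CC(=O)Oc1c(O[Si](C)(C)C)cc(COCc2cc(O[Si](C)(C)C)c(OC(C)=O)c(Br)c2Br)c(Br)c1Br
F13 | step 8 | bis(4-acetoxy-2,3-dibromo-5-hydroxybenzyl) ether | CC(=O)Oc1c(O)cc(COCc2cc(O)c(OC(C)=O)c(Br)c2Br)c(Br)c1Br
F14 | step 2 | methyl 2,3-dibromo-5-nitrobenzoate | COC(=O)c1cc(cc(Br)c1Br)[N+](=O)[O-]
F15 | step 2 | methyl 5-amino-2,3-dibromobenzoate | COC(=O)c1cc(N)cc(Br)c1Br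
F16 | step 2 | 3,4-dibromo-5-(methoxycarbonyl)benzenediazonium hydrogen sulfate | COC(=O)c1cc(cc(Br)c1Br)[N+]#N.OS(=O)(=O)[O-]
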